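## Structural features

The target is a (2S)-flavanone: a chroman-4-one in which benzo ring A is fused to the dihydropyranone ring C through C4a and C8a, with a 3,4-dimethoxyphenyl ring B on C2. Ring A is fully substituted. C5, C6 and C7 carry methoxy groups, C8 a free hydroxyl, C8a the ring oxygen O1 and C4a the C4 carbonyl, so five contiguous oxygens must be placed and only the one on C8 left unmethylated. C2 is the only stereocentre; it has no stereogenic neighbour, but it is benzylic, bonded to O1 and β to the C4 ketone. That arrangement is the fragile point: base (and strong acid) can open ring C by retro-oxa-Michael reaction to the 2'-hydroxychalcone, and reclosure racemises C2. The pentaoxygenated ring A with its free C8 phenol is easily oxidised, and the C5 methoxy group peri to the carbonyl is the methyl ether most easily lost to Lewis acids. The real difficulty is twofold: a regiochemically unambiguous build-up of ring A with one differentiated oxygen, and a non-equilibrating way to fix C2. The key step exploits the fact that C2 bears O1, ring B and C3, which is the pattern of a branched O-allylation product. Attack of the ring A phenoxide on the aryl-bearing terminus of a 3,4-dimethoxycinnamyl unit forms O1–C2, sets C2, and leaves a vinyl group whose inner carbon is C3. A vinyl group on C4a (the future C4) later meets it by metathesis.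

## Logic of the disconnections

19 to 18: only the O–CH2Ph bond on the C8 oxygen is cut. A free C8 phenol could not be carried through the phenoxide chemistry and the oxidations, and a benzyl ether is orthogonal to the five methyl ethers. The forward step must remove it under neutral conditions that spare the benzylic C2–O1 bond and the C4 ketone.

18 to 17: the C4 carbonyl is taken back to the alcohol level. This keeps the base-labile β-aryloxy ketone out of the route until the last two, neutral steps. The forward oxidation must be non-basic and must not touch the electron-rich ring A.

17 to 16: the C4–O bond is cut, leaving the C3=C4 alkene. This removes a functional group and exposes a ring alkene that metathesis can make. The forward hydration must put oxygen on the benzylic carbon C4 and must not ionise the C2–O1 bond.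

16 to 15: the C3=C4 bond is cut. Ring C opens to an aryl ether with one vinyl group on C2 and one on C4a, so the bicycle becomes an acyclic union of two arenes. The forward ring closure must not let the double bond migrate towards C2. The S descriptor is the same in 15, 16, 18 and 19 because the ranking O1 > ring B > C3 does not change.

15 to 11 and 14: the O1–C2 bond is cut. This divides the molecule into a ring A half and a ring B half of similar size, and the only stereocentre is formed in the act of joining them. The forward step must attack the branched terminus, select one face, and tolerate a phenoxide flanked on both sides.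

11 to 10: the terminal C=C bond of the vinyl group is cut back to an aldehyde. The vinylphenol is not a storable compound, the aldehyde is. The forward olefination has to work on a hindered aldehyde that is deactivated as its phenoxide.

10 to 8 (through 9): the C4a–C4 bond is cut, removing the formyl carbon. Compound 8 has exactly one unsubstituted ring carbon, ortho to its hydroxyl, so the forward formylation has no regiochemical choice.

8 to 6 (through 7): the aryl C–O bond of the future O1 is cut and replaced by an aryl–CHO bond. A formyl group is a place-holder for oxygen that can be introduced ortho to a phenol with certainty. The forward oxidation needs aryl rather than hydride migration and must not over-oxidise the product phenol.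

6 to 5: the O–benzyl bond is cut. At this stage the future C8 oxygen is the only phenol in the molecule, so it can be marked without any selectivity problem.

5 to 3 (through 4): the aryl–CHO bond is cut. The single free ortho position of 3 guarantees where the carbon, and later the fifth oxygen, goes.

3 to 1 (through 2): the aryl C–O bond is cut back to the formyl group of a bulk aldehyde that already carries the three contiguous methoxy groups.

14 to 13 to 12: the carbonate C–O bond is cut, then the allylic alcohol is traced to the ester. Both steps are functional-group changes on a commercial E-cinnamate. The reduction must be 1,2-selective and leave the E alkene alone.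

## Other disconnections considered

Alternative 1: The cut is the C8–C8a bond, and with it the whole of ring A. Ring A is traced to the four-carbon unit of dimethyl squarate A3 and to the C4a=C8a enol-ether double bond of a 2-aryl-4-silyloxy-dihydropyran.
- Forward key step: heating the cyclobutenone A2 (4-[(2S,4S)-4-(tert-butyldimethylsilyloxy)-2-(3,4-dimethoxyphenyl)-3,4-dihydro-2H-pyran-5-yl]-2,3,4-trimethoxycyclobut-2-en-1-one) should open the four-membered ring to a dienylketene. This closes by 6π electrocyclisation and tautomerises to the phenol A1, (2S,4S)-4-(tert-butyldimethylsilyloxy)-2-(3,4-dimethoxyphenyl)-5,6,7-trimethoxychroman-8-ol.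
- In favour: the three methoxy groups and the free C8 hydroxyl come out in fixed positions from the connectivity of A2. Ring A needs no formylation/Dakin sequence and no protecting group on C8. On regiochemical economy of ring A this is better than the chosen plan. The cascade is thermal and needs no catalyst.
- Against: C2 has to be made beforehand in the dihydropyran, for instance by a catalytic asymmetric hetero-Diels–Alder reaction, and a second, disposable stereocentre at C4 has to be carried. The enol ether with its allylic silyl ether is acid-labile. The vinyl-metal addition and a thermolysis above 100 °C are run on the chiral, most valuable fragment. After the key step the C4 silyl ether must be removed and C4 oxidised next to a free, very electron-rich C8 phenol, which invites quinone formation or costs a protection/deprotection pair.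
- Comparison, structure: both plans keep C4 at the alcohol level and oxidise late, so they are equal there.
- Comparison, mechanism: the pericyclic cascade is intrinsically regiospecific, whereas the iridium step relies on catalyst control. The iridium step, however, creates C2 in the joining event, while here stereocontrol is a separate, earlier problem.
- Comparison, step economy: ring A arrives in about three operations from A3 instead of six, but the dihydropyran partner and the longer end game are expected to make the total equal at best. The sequence is linear on the chiral fragment where the chosen plan is convergent.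

Alternative 2: The cut is the C8–O bond.
- Forward key step: a peracid adds to the C8 aldehyde of the flavanone A5, (2S)-2-(3,4-dimethoxyphenyl)-5,6,7-trimethoxy-4-oxochromane-8-carbaldehyde. The ring A carbon migrates to oxygen and the aryl formate A4, (2S)-2-(3,4-dimethoxyphenyl)-5,6,7-trimethoxy-4-oxochroman-8-yl formate, results. Mild solvolysis would then free the phenol.
- In favour: ring A of A5 needs only three methoxy groups and one carbon substituent. The formate is its own protecting group, so no benzyl ether is carried; protecting-group economy is better than in the chosen plan. The reaction type is the one the chosen plan already uses in steps 1 and 4, so the reliability of the reaction class is equal.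
- Against: the oxidation is asked of the last, most valuable intermediate. Its C4 aryl ketone can undergo Baeyer–Villiger insertion, and its migrating ring is acyl-substituted and less inclined to migrate than in 1 or 6, so oxidation to the carboxylic acid competes. Formate removal must avoid base because of C2. The disconnection says nothing about C2: the formyl group would have to survive, or be introduced after, whatever asymmetric flavanone construction is used. Formylation of a finished flavanone at C8 competes with ring B and uses Lewis acids that threaten C2 and the C5 methoxy group.
- Comparison, structure: the alternative is simpler in ring A and free of protecting groups.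
- Comparison, mechanism: it concentrates a chemoselectivity problem (aldehyde against ketone, aryl against hydride shift) at the end, whereas the chosen plan runs the same oxidation on simple benzaldehydes at the start.
- Comparison, step economy: it could be two or three steps shorter in ring A, but it needs a separate answer for C2, which the chosen plan builds into its bond-forming step.

Alternative 3: The cut takes C4a–C4, C4–C3 and O1–C2 at once.
- Forward key step: the iodophenol A7 (2-(benzyloxy)-6-iodo-3,4,5-trimethoxyphenol), carbon monoxide A9 and the alkyne A8 (4-ethynyl-1,2-dimethoxybenzene) would combine under a palladium–phosphine catalyst and a secondary amine. Oxidative addition, carbonyl insertion, alkynylation to an ortho-hydroxyaryl ynone and 6-endo closure would give the flavone A6, 8-(benzyloxy)-2-(3,4-dimethoxyphenyl)-5,6,7-trimethoxy-4H-chromen-4-one.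
- In favour: three bonds and ring C in one operation from two fragments. A7 is one iodination away from phenol 8 of the chosen route. On convergence and on step count to the ring system this is better than the chosen plan. The flavone is robust and cannot racemise.
- Against: A6 is flat at C2. The stereocentre would have to be created afterwards by enantioselective reduction of the C2=C3 bond of an electron-rich, vinylogous-ester type enone. General methods for this are few, and over-reduction of C4=O is a standing risk. The benzyl ether would have to be removed within the same reductive regime. The ynone can also close in the 5-exo mode to the benzofuranone isomer, and the doubly flanked aryl iodide may couple directly with the alkyne before carbonyl insertion.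
- Comparison, structure: the skeleton is reached faster, but at the wrong oxidation level and without stereochemistry.
- Comparison, mechanism: palladium carbonylation and iridium allyl chemistry are about equal in predictability, but here the selectivity that matters is deferred to a harder step.
- Comparison, step economy: shorter to A6, about equal overall once asymmetric reduction and deprotection are added, and with the stereochemical risk at the end of the route instead of the middle.

Key step: step 9

Assumption: the (Sa,Sc,Sc) antipode of the binaphthol N,N-bis(1-phenylethyl)phosphoramidite is taken as the one that leads to the S ether 15, which is the usual sense of induction of these iridacycles with aryl-substituted allyl carbonates and heteroatom nucleophiles as far as can be judged without a test run; if a first run shows the opposite sense, the (Ra,Rc,Rc) ligand is used and nothing else changes.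

## Route

Step 1
Reactants: 1 2,3,4-trimethoxybenzaldehyde
Product: 3 2,3,4-trimethoxyphenol, via 2,3,4-trimethoxyphenyl formate 2 (not isolated)
Conditions: 30% aq. H2O2 (1.3 equiv), H2SO4 (cat.), MeOH, 0 °C to rt
Reagents that add atoms: hydrogen peroxide, OO
Why: Acid-catalysed Dakin oxidation: the peroxide adduct of the aldehyde rearranges with migration of the aryl group, which the ortho and para methoxy donors favour over hydride shift, and the formate 2 is methanolysed in the same pot.

Step 2
Reactants: 3 2,3,4-trimethoxyphenol
Product: 5 2-hydroxy-3,4,5-trimethoxybenzaldehyde, via 6-(hydroxymethyl)-2,3,4-trimethoxyphenol 4 (not isolated)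
Conditions: MgCl2 (1.5 equiv), Et3N (3.75 equiv), (CH2O)n (6.75 equiv), MeCN, reflux; then 1 M HCl
Reagents that add atoms: paraformaldehyde (as formaldehyde), C=O
Why: Magnesium-mediated ortho-formylation (Casnati–Skattebøl): the magnesium phenoxide delivers formaldehyde to the only free ortho carbon (the para carbon bears OMe), and the hydroxymethyl intermediate 4 is oxidised in situ by a second formaldehyde through Oppenauer-type hydride transfer.

Step 3
Reactants: 5 2-hydroxy-3,4,5-trimethoxybenzaldehyde
Product: 6 2-(benzyloxy)-3,4,5-trimethoxybenzaldehyde
Conditions: BnBr (1.2 equiv), K2CO3 (2 equiv), DMF, 60 °C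
Reagents that add atoms: benzyl bromide, BrCc1ccccc1
Why: Williamson O-benzylation of the only phenol present; it marks the future C8 oxygen while the other three oxygens are already methyl ethers.

Step 4
Reactants: 6 2-(benzyloxy)-3,4,5-trimethoxybenzaldehyde
Product: 8 2-(benzyloxy)-3,4,5-trimethoxyphenol, via 2-(benzyloxy)-3,4,5-trimethoxyphenyl formate 7 (not isolated)
Conditions: 30% aq. H2O2 (1.3 equiv), H2SO4 (cat.), MeOH, 0 °C to rt
Reagents that add atoms: hydrogen peroxide, OO
Why: Second Dakin oxidation: the formyl carbon is replaced by hydroxyl, so the fifth ring oxygen (the future O1) appears exactly where the formyl group stood; the ortho benzyloxy and para methoxy groups drive aryl migration, and benzyl and methyl ethers are inert to dilute acidic peroxide.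

Step 5
Reactants: 8 2-(benzyloxy)-3,4,5-trimethoxyphenol
Product: 10 3-(benzyloxy)-2-hydroxy-4,5,6-trimethoxybenzaldehyde, via 2-(benzyloxy)-6-(hydroxymethyl)-3,4,5-trimethoxyphenol 9 (not isolated)
Conditions: MgCl2 (1.5 equiv), Et3N (3.75 equiv), (CH2O)n (6.75 equiv), MeCN, reflux; then 1 M HCl
Reagents that add atoms: paraformaldehyde (as formaldehyde), C=O
Why: The same magnesium-mediated ortho-formylation; 8 has a single unsubstituted ring carbon, ortho to the hydroxyl, so the regiochemistry is forced and the new aldehyde carbon is the future C4.

Step 6
Reactants: 10 3-(benzyloxy)-2-hydroxy-4,5,6-trimethoxybenzaldehyde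
Product: 11 2-(benzyloxy)-6-ethenyl-3,4,5-trimethoxyphenol
Conditions: Ph3PCH3Br (2.5 equiv), KOt-Bu (2.5 equiv), THF, 0 °C to rt; aq. NH4Cl; used at once
Reagents that add atoms: methyltriphenylphosphonium bromide, C[P+](c1ccccc1)(c1ccccc1)c1ccccc1.[Br-]
Why: Wittig methylenation with excess ylide (one equivalent of base is taken by the phenol); the non-stabilised ylide is reactive enough for the hindered, phenoxide-deactivated aldehyde, and the electron-rich vinylphenol is carried forward without storage.

Step 7
Reactants: 12 methyl (E)-3-(3,4-dimethoxyphenyl)prop-2-enoate
Product: 13 (E)-3-(3,4-dimethoxyphenyl)prop-2-en-1-ol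
Conditions: i-Bu2AlH (2.5 equiv), CH2Cl2, −78 to 0 °C; aq. potassium sodium tartrate (KNaC4H4O6)
Reagents that add atoms: none
Why: 1,2-Reduction of the α,β-unsaturated ester by the aluminium hydride at low temperature gives the allylic alcohol and leaves the E alkene untouched.

Step 8
Reactants: 13 (E)-3-(3,4-dimethoxyphenyl)prop-2-en-1-ol
Product: 14 (E)-3-(3,4-dimethoxyphenyl)allyl methyl carbonate
Conditions: ClCO2Me (1.3 equiv), pyridine (2 equiv), CH2Cl2, 0 °C
Reagents that add atoms: methyl chloroformate, COC(Cl)=O
Why: Acylation of the primary allylic alcohol gives the carbonate, a leaving group that releases its own base (methoxide) when it ionises on the metal.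

Step 9
Reactants: 11 2-(benzyloxy)-6-ethenyl-3,4,5-trimethoxyphenol; 14 (E)-3-(3,4-dimethoxyphenyl)allyl methyl carbonate (1.3 equiv)
Product: 15 (S)-1-(3,4-dimethoxyphenyl)allyl 2-(benzyloxy)-6-ethenyl-3,4,5-trimethoxyphenyl ether
Conditions: [Ir(cod)Cl]2 (2 mol%), (Sa,Sc,Sc)-O,O'-(1,1'-binaphthyl-2,2'-diyl) N,N-bis(1-phenylethyl)phosphoramidite (4 mol%), pre-activated with n-PrNH2 (THF, 50 °C, then evaporated); K3PO4 (0.5 equiv), THF, rt to 35 °C, Ar, dark
Reagents that add atoms: none
Why: This is iridium-catalysed asymmetric allylic etherification, the known branched- and enantioselective O-allylation of phenoxides (2-vinylphenoxides included) with cinnamyl carbonates. The cyclometalated phosphoramidite complex of monovalent iridium ionises 14 to an η3-allyl complex of trivalent iridium with loss of CO2 and methoxide, and the methoxide deprotonates 11. The phenoxide then attacks from the face remote from the metal at the aryl-substituted allyl terminus, where the 3,4-dimethoxyphenyl group concentrates positive charge, forming O1–C2 and leaving the vinyl group whose inner carbon becomes C3. No ring is closed. The new C2 stereocentre is controlled by the catalyst alone: the chiral iridacycle binds one enantioface of the allyl fragment, and the ligand antipode is chosen to give S. The step needs branched over linear attack and facial selectivity, both supplied by the catalyst and reinforced by the aryl substituent, and O- over C-allylation, which the substrate secures because every ring carbon of 11 is substituted. The reaction is run near room temperature and stopped at full conversion so that the electron-rich ether does not re-ionise on the catalyst and lose enantiopurity.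

Step 10
Reactants: 15 (S)-1-(3,4-dimethoxyphenyl)allyl 2-(benzyloxy)-6-ethenyl-3,4,5-trimethoxyphenyl ether
Product: 16 (2S)-8-(benzyloxy)-2-(3,4-dimethoxyphenyl)-5,6,7-trimethoxy-2H-chromene
Conditions: second-generation Grubbs catalyst (H2IMes)(PCy3)Cl2Ru=CHPh (5 mol%), 1,4-benzoquinone (10 mol%), CH2Cl2 (0.01 M), 40 °C, Ar, dark
Reagents that add atoms: none
Why: Ring-closing metathesis: the ruthenium carbene loads on the unhindered allylic vinyl group and closes the six-membered ring onto the styrenyl vinyl group with loss of ethene, forming C3=C4; C2 takes no part, and benzoquinone intercepts ruthenium hydrides that would move the double bond.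

Step 11
Reactants: 16 (2S)-8-(benzyloxy)-2-(3,4-dimethoxyphenyl)-5,6,7-trimethoxy-2H-chromene
Product: 17 (2S)-8-(benzyloxy)-2-(3,4-dimethoxyphenyl)-5,6,7-trimethoxychroman-4-ol (mixture of C4 epimers)
Conditions: Co(acac)2 (20 mol%), PhSiH3 (2.5 equiv), O2 (1 atm), THF, rt
Reagents that add atoms: dioxygen, O=O
Why: Mukaiyama hydration: a cobalt hydride transfers a hydrogen atom to C3, giving the C4 radical stabilised by ring A, which is trapped by O2 and reduced to the alcohol, so oxygen enters at C4 only; C2 is untouched and the C4 epimer mixture converges in step 12.

Step 12
Reactants: 17 (2S)-8-(benzyloxy)-2-(3,4-dimethoxyphenyl)-5,6,7-trimethoxychroman-4-ol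
Product: 18 (2S)-8-(benzyloxy)-2-(3,4-dimethoxyphenyl)-5,6,7-trimethoxychroman-4-one
Conditions: Dess–Martin periodinane (1.3 equiv), NaHCO3 (4 equiv), CH2Cl2, 0 °C to rt
Reagents that add atoms: none
Why: Dess–Martin oxidation of the secondary benzylic alcohol under buffered, non-basic conditions takes both epimers to the ketone without opening ring C, so C2 keeps its configuration.

Step 13
Reactants: 18 (2S)-8-(benzyloxy)-2-(3,4-dimethoxyphenyl)-5,6,7-trimethoxychroman-4-one
Product: 19 (2S)-2-(3,4-dimethoxyphenyl)-8-hydroxy-5,6,7-trimethoxychroman-4-one
Conditions: H2 (1 atm), 10% Pd/C, EtOAc, rt; filtered as soon as 18 is consumed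
Reagents that add atoms: none
Why: Hydrogenolysis of the aryl benzyl ether over palladium in a neutral solvent; the O–benzyl bond should cleave well before the cyclic C2–O1 bond or the aryl ketone reacts, and no acid or base is present to racemise C2.

## Compound list

1 | 2,3,4-trimethoxybenzaldehyde | COc1ccc(C=O)c(OC)c1OC | starting material
2 | 2,3,4-trimethoxyphenyl formate | COc1ccc(OC=O)c(OC)c1OC | intermediate (not isolated)
3 | 2,3,4-trimethoxyphenol | COc1ccc(O)c(OC)c1OC | intermediate
4 | 6-(hydroxymethyl)-2,3,4-trimethoxyphenol (present as its magnesium salt) | OCc1cc(OC)c(OC)c(OC)c1O | intermediate (not isolated)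
5 | 2-hydroxy-3,4,5-trimethoxybenzaldehyde | O=Cc1cc(OC)c(OC)c(OC)c1O | intermediate
6 | 2-(benzyloxy)-3,4,5-trimethoxybenzaldehyde | O=Cc1cc(OC)c(OC)c(OC)c1OCc1ccccc1 | intermediate
7 | 2-(benzyloxy)-3,4,5-trimethoxyphenyl formate | O=COc1cc(OC)c(OC)c(OC)c1OCc1ccccc1 | intermediate (not isolated)
8 | 2-(benzyloxy)-3,4,5-trimethoxyphenol | Oc1cc(OC)c(OC)c(OC)c1OCc1ccccc1 | intermediate
9 | 2-(benzyloxy)-6-(hydroxymethyl)-3,4,5-trimethoxyphenol (present as its magnesium salt) | OCc1c(O)c(OCc2ccccc2)c(OC)c(OC)c1OC | intermediate (not isolated)
10 | 3-(benzyloxy)-2-hydroxy-4,5,6-trimethoxybenzaldehyde | O=Cc1c(O)c(OCc2ccccc2)c(OC)c(OC)c1OC | intermediate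
11 | 2-(benzyloxy)-6-ethenyl-3,4,5-trimethoxyphenol | C=Cc1c(O)c(OCc2ccccc2)c(OC)c(OC)c1OC | intermediate
12 | methyl (E)-3-(3,4-dimethoxyphenyl)prop-2-enoate | COC(=O)/C=C/c1ccc(OC)c(OC)c1 | starting material
13 | (E)-3-(3,4-dimethoxyphenyl)prop-2-en-1-ol | OC/C=C/c1ccc(OC)c(OC)c1 | intermediate
14 | (E)-3-(3,4-dimethoxyphenyl)allyl methyl carbonate | COC(=O)OC/C=C/c1ccc(OC)c(OC)c1 | intermediate
15 | (S)-1-(3,4-dimethoxyphenyl)allyl 2-(benzyloxy)-6-ethenyl-3,4,5-trimethoxyphenyl ether | COc1ccc([C@H](C=C)Oc2c(C=C)c(OC)c(OC)c(OC)c2OCc3ccccc3)cc1OC | intermediate
16 | (2S)-8-(benzyloxy)-2-(3,4-dimethoxyphenyl)-5,6,7-trimethoxy-2H-chromene | COc1ccc([C@@H]2C=Cc3c(OC)c(OC)c(OC)c(OCc4ccccc4)c3O2)cc1OC | intermediate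
17 | (2S)-8-(benzyloxy)-2-(3,4-dimethoxyphenyl)-5,6,7-trimethoxychroman-4-ol, C4 epimers | COc1ccc([C@@H]2CC(O)c3c(OC)c(OC)c(OC)c(OCc4ccccc4)c3O2)cc1OC | intermediate
18 | (2S)-8-(benzyloxy)-2-(3,4-dimethoxyphenyl)-5,6,7-trimethoxychroman-4-one | COc1ccc([C@@H]2CC(=O)c3c(OC)c(OC)c(OC)c(OCc4ccccc4)c3O2)cc1OC | intermediate
19 | (2S)-2-(3,4-dimethoxyphenyl)-8-hydroxy-5,6,7-trimethoxychroman-4-one | COc1ccc([C@@H]2CC(=O)c3c(c(O)c(OC)c(OC)c3OC)O2)cc1OC | target

## Step count and least certain steps

Total step count: 13. Longest linear sequence: 11 steps (steps 1 to 6, then 9 to 13); the cinnamyl arm (steps 7 and 8) joins at step 9.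

Step 9 (key step). The most likely failure is slow attack by the doubly ortho-substituted phenoxide. That would let methoxide compete for the allyl complex, raise the share of linear ether, and give the electron-rich branched ether time to re-ionise on the catalyst, so that enantiopurity erodes. The fallback leaves the allyl chemistry altogether, sets out from 10 and comes back at 18. Addition of excess HC≡CMgBr to 10 in THF should give 1-[3-(benzyloxy)-2-hydroxy-4,5,6-trimethoxyphenyl]prop-2-yn-1-ol F1. Oxidation of the benzylic propargylic alcohol with MnO2 in CH2Cl2 should give 1-[3-(benzyloxy)-2-hydroxy-4,5,6-trimethoxyphenyl]prop-2-yn-1-one F2. Treatment with Et2NH in EtOH should close it in the 6-endo mode to 8-(benzyloxy)-5,6,7-trimethoxy-4H-chromen-4-one F3. Enantioselective 1,4-addition of 3,4-dimethoxyphenylboronic acid to F3 would then give 18 directly. The catalyst would be Pd(OCOCF3)2 with a chiral pyridine–oxazoline ligand, or a rhodium–chiral diphosphine catalyst, with the ligand antipode chosen for 2S. This is the known asymmetric conjugate arylation of chromones to flavanones.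

Step 6. The olefination of the hindered aldehyde may stall at the phenoxide stage, and the electron-rich vinylphenol may oligomerise on work-up or on standing. The fallback changes the order of events, sets out from 10 (with 14) and comes back at 15. The iridium-catalysed etherification of step 9 is run on the aldehyde 10 itself and should give 3-(benzyloxy)-2-{[(1S)-1-(3,4-dimethoxyphenyl)prop-2-en-1-yl]oxy}-4,5,6-trimethoxybenzaldehyde F4. Wittig methylenation of F4 (Ph3P=CH2, THF, −78 to 0 °C), which now carries no acidic phenol, would give 15. The free vinylphenol is never handled.

Step 11. The radical hydration may be diverted by a second hydrogen-atom transfer to the C4 radical (net reduction to the flavan), by incomplete reduction of peroxide intermediates, or by oxidative damage to the electron-rich ring. The fallback replaces radical by ionic Markovnikov hydration, sets out from 16 and comes back at 17. Oxymercuration with Hg(OAc)2 in THF/H2O should give the 3-(acetoxymercurio) derivative of 17, [(2R)-8-(benzyloxy)-2-(3,4-dimethoxyphenyl)-4-hydroxy-5,6,7-trimethoxychroman-3-yl]mercury acetate F5 (C2 arranged as in 16), with water entering at the donor-stabilised benzylic carbon C4. Demercuration with NaBH4 in aqueous NaOH would then give 17.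

Step 13. The hydrogenolysis may run on into cleavage of the benzylic C2–O1 bond (opening ring C to a dihydrochalcone) or into reduction of the C4 ketone. The fallback swaps reduction for Lewis-acid dealkylation, sets out from 18 and comes back at 19. BCl3 with pentamethylbenzene as cation scavenger in CH2Cl2 at −78 °C should remove the benzyl group well before the methyl ethers react, including the C5 ether peri to the carbonyl, provided the mixture is quenched cold. No new compound arises on this way (F0).

## Further compounds

F1 | step 9 | 1-[3-(benzyloxy)-2-hydroxy-4,5,6-trimethoxyphenyl]prop-2-yn-1-ol | C#CC(O)c1c(O)c(OCc2ccccc2)c(OC)c(OC)c1OC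
F2 | step 9 | 1-[3-(benzyloxy)-2-hydroxy-4,5,6-trimethoxyphenyl]prop-2-yn-1-one | C#CC(=O)c1c(O)c(OCc2ccccc2)c(OC)c(OC)c1OC
F3 | step 9 | 8-(benzyloxy)-5,6,7-trimethoxy-4H-chromen-4-one | O=c1ccoc2c(OCc3ccccc3)c(OC)c(OC)c(OC)c12
F4 | step 6 | 3-(benzyloxy)-2-{[(1S)-1-(3,4-dimethoxyphenyl)prop-2-en-1-yl]oxy}-4,5,6-trimethoxybenzaldehyde | COc1ccc([C@H](C=C)Oc2c(C=O)c(OC)c(OC)c(OC)c2OCc3ccccc3)cc1OC
F5 | step 11 | [(2R)-8-(benzyloxy)-2-(3,4-dimethoxyphenyl)-4-hydroxy-5,6,7-trimethoxychroman-3-yl]mercury acetate (C2 arranged as in 16; C3 and C4 as formed) | COc1ccc([C@@H]2C([Hg]OC(C)=O)C(O)c3c(OC)c(OC)c(OC)c(OCc4ccccc4)c3O2)cc1OC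
F0 | step 13 | none | none
A1 | alternative 1 | (2S,4S)-4-(tert-butyldimethylsilyloxy)-2-(3,4-dimethoxyphenyl)-5,6,7-trimethoxychroman-8-ol | COc1ccc([C@@H]2C[C@H](O[Si](C)(C)C(C)(C)C)c3c(c(O)c(OC)c(OC)c3OC)O2)cc1OC
A2 | alternative 1 | 4-[(2S,4S)-4-(tert-butyldimethylsilyloxy)-2-(3,4-dimethoxyphenyl)-3,4-dihydro-2H-pyran-5-yl]-2,3,4-trimethoxycyclobut-2-en-1-one | COc1ccc([C@@H]2C[C@H](O[Si](C)(C)C(C)(C)C)C(C3(OC)C(OC)=C(OC)C3=O)=CO2)cc1OC
A3 | alternative 1 | dimethyl squarate (3,4-dimethoxycyclobut-3-ene-1,2-dione) | COC1=C(OC)C(=O)C1=O
A4 | alternative 2 | (2S)-2-(3,4-dimethoxyphenyl)-5,6,7-trimethoxy-4-oxochroman-8-yl formate | COc1ccc([C@@H]2CC(=O)c3c(c(OC=O)c(OC)c(OC)c3OC)O2)cc1OC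
A5 | alternative 2 | (2S)-2-(3,4-dimethoxyphenyl)-5,6,7-trimethoxy-4-oxochromane-8-carbaldehyde | COc1ccc([C@@H]2CC(=O)c3c(c(C=O)c(OC)c(OC)c3OC)O2)cc1OC
A6 | alternative 3 | 8-(benzyloxy)-2-(3,4-dimethoxyphenyl)-5,6,7-trimethoxy-4H-chromen-4-one | COc1ccc(-c2cc(=O)c3c(OC)c(OC)c(OC)c(OCc4ccccc4)c3o2)cc1OC
A7 | alternative 3 | 2-(benzyloxy)-6-iodo-3,4,5-trimethoxyphenol | Oc1c(I)c(OC)c(OC)c(OC)c1OCc1ccccc1
A8 | alternative 3 | 4-ethynyl-1,2-dimethoxybenzene | C#Cc1ccc(OC)c(OC)c1
A9 | alternative 3 | carbon monoxide | [C-]#[O+]
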